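**Retrosynthetic overview**

1. C11=C12 is made last by Julia–Kocienski olefination of a C11 aldehyde. Before that, C3–CH2CO2Me comes from attack of a ketene silyl acetal on the peroxycarbenium ion of a C3 methoxy peroxyacetal.
2. C7–C8 comes from a Wittig reaction of a C7 aldehyde with a C8–C11 ylide (C10 set by Evans allylation), then diimide. The C7 aldehyde comes from periodate cleavage of a C7–C8 diol.
3. The only ring, the 1,2-dioxane O1–O2–C3–C4–C5–C6, is closed at O1–C6: a C3 hydroperoxy acetal opens a C6–C7 Sharpless epoxide 6-exo with inversion. The plan rests on the peroxide-bearing quaternary carbon C6 (ethyl, chain, O1), which is set by the epoxide; the C7–C8 diol released is the handle for the chain.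
4. Precursor: C4 by Evans alkylation with an (E)-allylic bromide (C5–C8), C6/C7 by Sharpless epoxidation, and the C3 hydroperoxy acetal by ozonolysis of a methyl enol ether in methanol.

Key step: step 12

Remark: atoms carry the target numbering (ring O1, O2, C3–C6; chain C7–C14). C3 is carried as both methoxy-acetal epimers from step 11 to step 24 because it is ionised in step 25.

**Ring fragment up to the C7 aldehyde**

Step 1
Reactants: 1 (4R)-4-benzyl-1,3-oxazolidin-2-one; 2 butanoyl chloride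
Product: 3 (4R)-4-benzyl-3-butanoyl-1,3-oxazolidin-2-one
Conditions: Et3N, DMAP (cat.), CH2Cl2, 0 °C → rt
Reagents that add atoms: none
Why: N-acylation of the oxazolidinone by the acid chloride under DMAP catalysis installs the auxiliary that will control C4; no stereocentre is formed.

Step 2
Reactants: 4 (tert-butyldimethylsilyloxy)acetaldehyde; 5 triethyl 2-phosphonobutanoate
Product: 6 ethyl (2E)-4-{[tert-butyl(dimethyl)silyl]oxy}-2-ethylbut-2-enoate
Conditions: LiCl, DBU, MeCN, 0 °C → rt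
Reagents that add atoms: none
Why: Horner–Wadsworth–Emmons olefination under Masamune–Roush conditions should give mainly the (E)-enoate (ester trans to CH2OTBS, which places the future C8 cis to the C6 ethyl group), any (Z)-isomer being removed by chromatography.

Step 3
Reactants: 6 ethyl (2E)-4-{[tert-butyl(dimethyl)silyl]oxy}-2-ethylbut-2-enoate
Product: 7 (2E)-4-{[tert-butyl(dimethyl)silyl]oxy}-2-ethylbut-2-en-1-ol
Conditions: iBu2AlH, CH2Cl2, −78 → 0 °C; aq. potassium sodium tartrate
Reagents that add atoms: none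
Why: 1,2-reduction of the conjugated ester by the aluminium hydride gives the allylic alcohol without touching the silyl ether or the alkene geometry.

Step 4
Reactants: 7 (2E)-4-{[tert-butyl(dimethyl)silyl]oxy}-2-ethylbut-2-en-1-ol
Product: 8 {[(2E)-4-bromo-3-ethylbut-2-en-1-yl]oxy}(tert-butyl)dimethylsilane
Conditions: CBr4, PPh3, CH2Cl2, 0 °C
Reagents that add atoms: tetrabromomethane, BrC(Br)(Br)Br
Why: Appel bromination converts the primary allylic alcohol into the bromide by SN2 displacement of the oxyphosphonium ion under neutral conditions that the silyl ether tolerates.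

Step 5
Reactants: 3 (4R)-4-benzyl-3-butanoyl-1,3-oxazolidin-2-one; 8 {[(2E)-4-bromo-3-ethylbut-2-en-1-yl]oxy}(tert-butyl)dimethylsilane
Product: 10 (4R)-4-benzyl-3-[(2S,4E)-6-{[tert-butyl(dimethyl)silyl]oxy}-2,4-diethylhex-4-enoyl]-1,3-oxazolidin-2-one, via sodium enolate 9 (not isolated)
Conditions: NaN(SiMe3)2, THF, −78 °C; then 8, −78 → −30 °C
Reagents that add atoms: none
Why: Evans asymmetric alkylation: the chelated (Z)-sodium enolate is attacked by the allylic bromide on the face opposite the benzyl group, which forms C4–C5 and sets C4 as (S); the minor diastereomer is separable.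

Step 6
Reactants: 10 (4R)-4-benzyl-3-[(2S,4E)-6-{[tert-butyl(dimethyl)silyl]oxy}-2,4-diethylhex-4-enoyl]-1,3-oxazolidin-2-one
Product: 11 (2S,4E)-6-{[tert-butyl(dimethyl)silyl]oxy}-2,4-diethylhex-4-en-1-ol
Conditions: LiBH4, MeOH (1 equiv), THF, 0 °C
Reagents that add atoms: none
Why: Reductive cleavage of the imide by borohydride releases the primary C3 alcohol and the recoverable auxiliary without epimerising C4.

Step 7
Reactants: 11 (2S,4E)-6-{[tert-butyl(dimethyl)silyl]oxy}-2,4-diethylhex-4-en-1-ol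
Product: 12 (2S,4E)-6-{[tert-butyl(dimethyl)silyl]oxy}-2,4-diethylhex-4-enal
Conditions: Dess–Martin periodinane, NaHCO3, CH2Cl2, 0 °C → rt
Reagents that add atoms: none
Why: Dess–Martin oxidation gives the α-branched aldehyde under buffered, non-basic conditions that keep C4 intact.

Step 8
Reactants: 12 (2S,4E)-6-{[tert-butyl(dimethyl)silyl]oxy}-2,4-diethylhex-4-enal
Product: 13 tert-butyl{[(2E,5S)-3,5-diethyl-7-methoxyhepta-2,6-dien-1-yl]oxy}dimethylsilane (6E/6Z mixture)
Conditions: Ph3P(CH2OMe)Cl, KN(SiMe3)2, THF, 0 °C; then 12, −78 → 0 °C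
Reagents that add atoms: (methoxymethyl)triphenylphosphonium chloride, COC[P+](c1ccccc1)(c1ccccc1)c1ccccc1.[Cl-]
Why: Wittig methoxymethylenation with the preformed ylide at low temperature turns the aldehyde into a methyl enol ether (both geometries serve), chosen over a vinyl group so that the later ozonolysis can cleave in one direction only.

Step 9
Reactants: 13 tert-butyl{[(2E,5S)-3,5-diethyl-7-methoxyhepta-2,6-dien-1-yl]oxy}dimethylsilane
Product: 14 (2E,5S)-3,5-diethyl-7-methoxyhepta-2,6-dien-1-ol (6E/6Z mixture)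
Conditions: Bu4NF, THF, 0 °C → rt
Reagents that add atoms: none
Why: Fluoride cleaves the silyl ether and frees the C8 allylic alcohol that must direct the epoxidation; the enol ether is stable to these basic conditions.

Step 10
Reactants: 14 (2E,5S)-3,5-diethyl-7-methoxyhepta-2,6-dien-1-ol
Product: 15 [(2S,3S)-3-ethyl-3-[(2S)-2-ethyl-4-methoxybut-3-en-1-yl]oxiran-2-yl]methanol (enol ether E/Z mixture)
Conditions: Ti(OiPr)4 (10 mol%), L-(+)-diethyl tartrate (12 mol%), tBuOOH, 4 Å MS, CH2Cl2, −20 °C; aq. NaOH/NaCl work-up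
Reagents that add atoms: tert-butyl hydroperoxide, CC(C)(C)OO
Why: Sharpless asymmetric epoxidation: with L-(+)-tartrate the hydroxyl-directed oxygen transfer to the (E)-3,3-disubstituted allylic alcohol gives the (2S,3S)-epoxy alcohol under reagent control (the sense known for geraniol), fixing C6 and C7, while the enol ether has no directing group and should not react.

Step 11
Reactants: 15 [(2S,3S)-3-ethyl-3-[(2S)-2-ethyl-4-methoxybut-3-en-1-yl]oxiran-2-yl]methanol
Product: 18 [(2S,3S)-3-ethyl-3-[(2S)-2-ethyl-3-hydroperoxy-3-methoxypropyl]oxiran-2-yl]methanol (both C3 epimers), via primary ozonide 16 (not isolated), via carbonyl oxide 17 (not isolated)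
Conditions: O3, CH2Cl2/MeOH (4:1), NaHCO3, −78 °C; N2 purge, no reductant; concentrated cold and used crude
Reagents that add atoms: ozone, [O-][O+]=O; methanol, CO
Why: Ozonolysis of an enol ether in methanol: the primary ozonide fragments to methyl formate and the C3 carbonyl oxide, which methanol traps as the α-methoxy hydroperoxide (C3 unset), the epoxide and the alcohol being inert to ozone at −78 °C.

Step 12
Reactants: 18 [(2S,3S)-3-ethyl-3-[(2S)-2-ethyl-3-hydroperoxy-3-methoxypropyl]oxiran-2-yl]methanol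
Product: 19 (1S)-1-[(3R,5S)-3,5-diethyl-6-methoxy-1,2-dioxan-3-yl]ethane-1,2-diol (both acetal epimers; dioxane C3 is target C6)
Conditions: camphor-10-sulfonic acid (10 mol%), CH2Cl2, 0 °C; Et3N quench
Reagents that add atoms: none
Why: Protonation of the epoxide oxygen polarises the C6–O bond at the tertiary carbon, and the terminal oxygen of the C3 hydroperoxy group attacks C6 from the backside within the same molecule. The closest known reaction type is the acid-promoted intramolecular opening of an epoxide by a hydroperoxide, by which 1,2-dioxanes are made from epoxy hydroperoxides. The 1,2-dioxane O1–O2–C3–C4–C5–C6 closes in the 6-exo mode, the breaking C6–O bond lying outside the new ring. C6 is formed with inversion, so its configuration is dictated by the (2S,3S) Sharpless epoxide and not by any size difference between ethyl and the chain, while C7 keeps its configuration as the secondary alcohol. The step needs regioselectivity (C6 over C7) and stereospecificity: the tertiary carbon carries positive charge best and attack at C7 would be a 7-endo closure, so both factors direct the oxygen to C6. Both C3 epimers cyclise and C3 remains an unset methoxy acetal, which is intended because it is ionised in step 25.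

Step 13
Reactants: 19 (1S)-1-[(3R,5S)-3,5-diethyl-6-methoxy-1,2-dioxan-3-yl]ethane-1,2-diol
Product: 20 (3R,5S)-3,5-diethyl-6-methoxy-1,2-dioxane-3-carbaldehyde (both acetal epimers)
Conditions: NaIO4, NaHCO3, THF/H2O, 0 °C
Reagents that add atoms: none
Why: Periodate glycol cleavage of the 1,2-diol gives the non-enolisable C7 aldehyde on the quaternary carbon and formaldehyde; the dialkyl peroxide and the peroxyacetal are stable to periodate.

**Side-chain phosphonium salt and sulfone**

Step 14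
Reactants: 21 (4S)-4-benzyl-1,3-oxazolidin-2-one; 2 butanoyl chloride
Product: 22 (4S)-4-benzyl-3-butanoyl-1,3-oxazolidin-2-one
Conditions: Et3N, DMAP (cat.), CH2Cl2, 0 °C → rt
Reagents that add atoms: none
Why: N-acylation as in step 1, now with the (S)-auxiliary required for C10.

Step 15
Reactants: 22 (4S)-4-benzyl-3-butanoyl-1,3-oxazolidin-2-one; 23 allyl iodide
Product: 25 (4S)-4-benzyl-3-[(2R)-2-ethylpent-4-enoyl]-1,3-oxazolidin-2-one, via sodium enolate 24 (not isolated)
Conditions: NaN(SiMe3)2, THF, −78 °C; then 23, −78 → −40 °C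
Reagents that add atoms: none
Why: Evans asymmetric allylation: the chelated (Z)-sodium enolate reacts with allyl iodide on the face opposite the benzyl group, which sets C10 as (R).

Step 16
Reactants: 25 (4S)-4-benzyl-3-[(2R)-2-ethylpent-4-enoyl]-1,3-oxazolidin-2-one
Product: 26 (2R)-2-ethylpent-4-en-1-ol
Conditions: LiBH4, MeOH (1 equiv), THF, 0 °C
Reagents that add atoms: none
Why: Reductive removal of the auxiliary gives the primary alcohol (future C11) without touching C10.

Step 17
Reactants: 26 (2R)-2-ethylpent-4-en-1-ol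
Product: 27 tert-butyl{[(2R)-2-ethylpent-4-en-1-yl]oxy}diphenylsilane
Conditions: tBuPh2SiCl, imidazole, CH2Cl2, rt
Reagents that add atoms: tert-butyl(chloro)diphenylsilane, CC(C)(C)[Si](Cl)(c1ccccc1)c1ccccc1
Why: Silylation of the primary alcohol as a tert-butyldiphenylsilyl ether, a group that should survive the ylide, diimide and TiCl4 steps.

Step 18
Reactants: 27 tert-butyl{[(2R)-2-ethylpent-4-en-1-yl]oxy}diphenylsilane
Product: 29 (3R)-3-{[tert-butyl(diphenyl)silyl]oxymethyl}pentan-1-ol, via aldehyde 28 (not isolated)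
Conditions: O3, CH2Cl2, −78 °C; Me2S, −78 °C → rt; then NaBH4, MeOH, 0 °C
Reagents that add atoms: ozone, [O-][O+]=O
Why: Ozonolysis of the terminal alkene with reductive work-up removes one carbon, and borohydride reduces the resulting aldehyde to the C8 alcohol in the same flask.

Step 19
Reactants: 29 (3R)-3-{[tert-butyl(diphenyl)silyl]oxymethyl}pentan-1-ol
Product: 30 tert-butyl{[(2R)-2-ethyl-4-iodobutyl]oxy}diphenylsilane
Conditions: I2, PPh3, imidazole, CH2Cl2, 0 °C → rt
Reagents that add atoms: iodine, II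
Why: Appel-type iodination of the primary alcohol by SN2 displacement of the oxyphosphonium ion.

Step 20
Reactants: 30 tert-butyl{[(2R)-2-ethyl-4-iodobutyl]oxy}diphenylsilane
Product: 31 [(3R)-3-{[tert-butyl(diphenyl)silyl]oxymethyl}pentyl]triphenylphosphonium iodide
Conditions: PPh3, MeCN, 80 °C
Reagents that add atoms: triphenylphosphine, c1ccccc1P(c1ccccc1)c1ccccc1
Why: SN2 quaternisation of triphenylphosphine by the primary iodide gives the Wittig salt.

Step 21
Reactants: 32 1-phenyl-1H-tetrazole-5-thiol; 33 1-bromopropane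
Product: 34 1-phenyl-5-(propylsulfanyl)-1H-tetrazole
Conditions: K2CO3, acetone, 56 °C
Reagents that add atoms: none
Why: S-alkylation of the tetrazole thiolate by the primary bromide (SN2).

Step 22
Reactants: 34 1-phenyl-5-(propylsulfanyl)-1H-tetrazole
Product: 35 1-phenyl-5-(propylsulfonyl)-1H-tetrazole
Conditions: H2O2 (30% aq.), (NH4)6Mo7O24·4H2O (cat.), EtOH, 0 °C → rt
Reagents that add atoms: hydrogen peroxide, OO
Why: Molybdate-catalysed oxidation of the sulfide with hydrogen peroxide gives the tetrazolyl sulfone for the Julia–Kocienski olefination.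

**Coupling and completion**

Step 23
Reactants: 31 [(3R)-3-{[tert-butyl(diphenyl)silyl]oxymethyl}pentyl]triphenylphosphonium iodide; 20 (3R,5S)-3,5-diethyl-6-methoxy-1,2-dioxane-3-carbaldehyde
Product: 37 tert-butyl{[(2R,4Z)-5-[(3R,5S)-3,5-diethyl-6-methoxy-1,2-dioxan-3-yl]-2-ethylpent-4-en-1-yl]oxy}diphenylsilane (both acetal epimers), via phosphorus ylide 36 (not isolated)
Conditions: NaN(SiMe3)2 (slightly less than 1 equiv per salt), THF, −78 → 0 °C; then 20, −78 → 0 °C
Reagents that add atoms: none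
Why: Wittig olefination of the non-enolisable C7 aldehyde with the unstabilised ylide forms C7=C8 (mainly Z, of no consequence) at low temperature, conditions under which dialkyl peroxides and peroxyacetals survive ylides.

Step 24
Reactants: 37 tert-butyl{[(2R,4Z)-5-[(3R,5S)-3,5-diethyl-6-methoxy-1,2-dioxan-3-yl]-2-ethylpent-4-en-1-yl]oxy}diphenylsilane
Product: 38 tert-butyl{[(2R)-5-[(3S,5S)-3,5-diethyl-6-methoxy-1,2-dioxan-3-yl]-2-ethylpentyl]oxy}diphenylsilane (both acetal epimers)
Conditions: KO2CN=NCO2K (excess, in portions), AcOH, MeOH/CH2Cl2, 0 °C → rt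
Reagents that add atoms: none
Why: Diimide reduction: diimide generated from the azodicarboxylate transfers H2 to C7=C8 by concerted syn addition and leaves the O–O bond untouched, which is why the C11=C12 alkene is introduced only afterwards.

Step 25
Reactants: 38 tert-butyl{[(2R)-5-[(3S,5S)-3,5-diethyl-6-methoxy-1,2-dioxan-3-yl]-2-ethylpentyl]oxy}diphenylsilane; 39 1-(tert-butyldimethylsilyloxy)-1-methoxyethene
Product: 41 methyl 2-[(3S,4S,6S)-6-[(4R)-5-{[tert-butyl(diphenyl)silyl]oxy}-4-ethylpentyl]-4,6-diethyl-1,2-dioxan-3-yl]acetate, via peroxycarbenium ion 40 (not isolated)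
Conditions: TiCl4 (1.1 equiv), 39 (3 equiv), CH2Cl2, −78 °C
Reagents that add atoms: none
Why: Mukaiyama-type substitution of an alkoxy-1,2-dioxane: TiCl4 ionises the peroxyacetal to the peroxycarbenium ion, whose half-chair keeps the C4 ethyl pseudo-equatorial (otherwise it would be 1,3-diaxial to the C6 ethyl), so axial attack of the ketene silyl acetal should place the C3 substituent cis to the C4 ethyl group, the minor C3 epimer being removed by chromatography.

Step 26
Reactants: 41 methyl 2-[(3S,4S,6S)-6-[(4R)-5-{[tert-butyl(diphenyl)silyl]oxy}-4-ethylpentyl]-4,6-diethyl-1,2-dioxan-3-yl]acetate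
Product: 42 methyl 2-[(3S,4S,6S)-4,6-diethyl-6-[(4R)-4-ethyl-5-hydroxypentyl]-1,2-dioxan-3-yl]acetate
Conditions: HF·pyridine, pyridine/THF, 0 °C → rt
Reagents that add atoms: none
Why: Fluoride-mediated desilylation under weakly acidic conditions avoids base-induced opening of the β-peroxy ester.

Step 27
Reactants: 42 methyl 2-[(3S,4S,6S)-4,6-diethyl-6-[(4R)-4-ethyl-5-hydroxypentyl]-1,2-dioxan-3-yl]acetate
Product: 43 methyl 2-[(3S,4S,6S)-4,6-diethyl-6-[(4R)-4-ethyl-5-oxopentyl]-1,2-dioxan-3-yl]acetate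
Conditions: Dess–Martin periodinane, NaHCO3, CH2Cl2, 0 °C → rt; used at once
Reagents that add atoms: none
Why: Dess–Martin oxidation gives the α-branched C11 aldehyde under neutral conditions compatible with the peroxide and with the C10 stereocentre.

Step 28
Reactants: 43 methyl 2-[(3S,4S,6S)-4,6-diethyl-6-[(4R)-4-ethyl-5-oxopentyl]-1,2-dioxan-3-yl]acetate; 35 1-phenyl-5-(propylsulfonyl)-1H-tetrazole
Product: 45 methyl 2-[(3S,4S,6S)-4,6-diethyl-6-[(4R,5E)-4-ethyloct-5-en-1-yl]-1,2-dioxan-3-yl]acetate, via potassium sulfonyl carbanion 44 (not isolated)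
Conditions: 35, KN(SiMe3)2, DME, −60 °C, 30 min; then 43, −60 °C → rt
Reagents that add atoms: none
Why: Julia–Kocienski olefination: addition of the premetalated tetrazolyl sulfone to the α-branched aldehyde, Smiles rearrangement and loss of SO2 should give the (E)-C11=C12 alkene, and premetalation at low temperature leaves no free amide base to enolise the ester or epimerise C10.

**Compound list**

1 | (4R)-4-benzyl-1,3-oxazolidin-2-one | O=C1OC[C@@H](Cc2ccccc2)N1 | starting material
2 | butanoyl chloride | CCCC(Cl)=O | starting material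
3 | (4R)-4-benzyl-3-butanoyl-1,3-oxazolidin-2-one | CCCC(=O)N1C(=O)OC[C@H]1Cc2ccccc2 | intermediate
4 | (tert-butyldimethylsilyloxy)acetaldehyde | O=CCO[Si](C)(C)C(C)(C)C | starting material
5 | triethyl 2-phosphonobutanoate | CCOC(=O)C(CC)P(=O)(OCC)OCC | starting material
6 | ethyl (2E)-4-{[tert-butyl(dimethyl)silyl]oxy}-2-ethylbut-2-enoate | CCOC(=O)/C(CC)=C/CO[Si](C)(C)C(C)(C)C | intermediate
7 | (2E)-4-{[tert-butyl(dimethyl)silyl]oxy}-2-ethylbut-2-en-1-ol | OC/C(CC)=C/CO[Si](C)(C)C(C)(C)C | intermediate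
8 | {[(2E)-4-bromo-3-ethylbut-2-en-1-yl]oxy}(tert-butyl)dimethylsilane | BrC/C(CC)=C/CO[Si](C)(C)C(C)(C)C | intermediate
9 | sodium (Z)-enolate of 3 | CC/C=C(\[O-])N1C(=O)OC[C@H]1Cc2ccccc2.[Na+] | intermediate
10 | (4R)-4-benzyl-3-[(2S,4E)-6-{[tert-butyl(dimethyl)silyl]oxy}-2,4-diethylhex-4-enoyl]-1,3-oxazolidin-2-one | CC[C@@H](C/C(CC)=C/CO[Si](C)(C)C(C)(C)C)C(=O)N1C(=O)OC[C@H]1Cc2ccccc2 | intermediate
11 | (2S,4E)-6-{[tert-butyl(dimethyl)silyl]oxy}-2,4-diethylhex-4-en-1-ol | CC[C@@H](C/C(CC)=C/CO[Si](C)(C)C(C)(C)C)CO | intermediate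
12 | (2S,4E)-6-{[tert-butyl(dimethyl)silyl]oxy}-2,4-diethylhex-4-enal | CC[C@@H](C/C(CC)=C/CO[Si](C)(C)C(C)(C)C)C=O | intermediate
13 | tert-butyl{[(2E,5S)-3,5-diethyl-7-methoxyhepta-2,6-dien-1-yl]oxy}dimethylsilane (6E/6Z mixture) | CC[C@@H](C/C(CC)=C/CO[Si](C)(C)C(C)(C)C)C=COC | intermediate
14 | (2E,5S)-3,5-diethyl-7-methoxyhepta-2,6-dien-1-ol (6E/6Z mixture) | CC[C@@H](C/C(CC)=C/CO)C=COC | intermediate
15 | [(2S,3S)-3-ethyl-3-[(2S)-2-ethyl-4-methoxybut-3-en-1-yl]oxiran-2-yl]methanol (enol ether E/Z mixture) | OC[C@@H]1O[C@@]1(CC)C[C@H](CC)C=COC | intermediate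
16 | primary ozonide of 15, [(2S,3S)-3-ethyl-3-[(2S)-2-(5-methoxy-1,2,3-trioxolan-4-yl)butyl]oxiran-2-yl]methanol | OC[C@@H]1O[C@@]1(CC)C[C@H](CC)C2OOOC2OC | intermediate
17 | C3 carbonyl oxide (Criegee zwitterion) carrying the epoxy alcohol | OC[C@@H]1O[C@@]1(CC)C[C@H](CC)C=[O+][O-] | intermediate
18 | [(2S,3S)-3-ethyl-3-[(2S)-2-ethyl-3-hydroperoxy-3-methoxypropyl]oxiran-2-yl]methanol (both C3 epimers; key-step precursor) | OC[C@@H]1O[C@@]1(CC)C[C@H](CC)C(OC)OO | intermediate
19 | (1S)-1-[(3R,5S)-3,5-diethyl-6-methoxy-1,2-dioxan-3-yl]ethane-1,2-diol (both acetal epimers; key-step product) | OC[C@H](O)[C@@]1(CC)C[C@H](CC)C(OC)OO1 | intermediate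
20 | (3R,5S)-3,5-diethyl-6-methoxy-1,2-dioxane-3-carbaldehyde (both acetal epimers) | O=C[C@@]1(CC)C[C@H](CC)C(OC)OO1 | intermediate
21 | (4S)-4-benzyl-1,3-oxazolidin-2-one | O=C1OC[C@H](Cc2ccccc2)N1 | starting material
22 | (4S)-4-benzyl-3-butanoyl-1,3-oxazolidin-2-one | CCCC(=O)N1C(=O)OC[C@@H]1Cc2ccccc2 | intermediate
23 | allyl iodide (3-iodoprop-1-ene) | C=CCI | starting material
24 | sodium (Z)-enolate of 22 | CC/C=C(\[O-])N1C(=O)OC[C@@H]1Cc2ccccc2.[Na+] | intermediate
25 | (4S)-4-benzyl-3-[(2R)-2-ethylpent-4-enoyl]-1,3-oxazolidin-2-one | C=CC[C@@H](CC)C(=O)N1C(=O)OC[C@@H]1Cc2ccccc2 | intermediate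
26 | (2R)-2-ethylpent-4-en-1-ol | C=CC[C@@H](CC)CO | intermediate
27 | tert-butyl{[(2R)-2-ethylpent-4-en-1-yl]oxy}diphenylsilane | C=CC[C@@H](CC)CO[Si](c1ccccc1)(c1ccccc1)C(C)(C)C | intermediate
28 | (3R)-3-{[tert-butyl(diphenyl)silyl]oxymethyl}pentanal | O=CC[C@@H](CC)CO[Si](c1ccccc1)(c1ccccc1)C(C)(C)C | intermediate
29 | (3R)-3-{[tert-butyl(diphenyl)silyl]oxymethyl}pentan-1-ol | OCC[C@@H](CC)CO[Si](c1ccccc1)(c1ccccc1)C(C)(C)C | intermediate
30 | tert-butyl{[(2R)-2-ethyl-4-iodobutyl]oxy}diphenylsilane | ICC[C@@H](CC)CO[Si](c1ccccc1)(c1ccccc1)C(C)(C)C | intermediate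
31 | [(3R)-3-{[tert-butyl(diphenyl)silyl]oxymethyl}pentyl]triphenylphosphonium iodide | c1ccccc1[P+](c1ccccc1)(c1ccccc1)CC[C@@H](CC)CO[Si](c1ccccc1)(c1ccccc1)C(C)(C)C.[I-] | intermediate
32 | 1-phenyl-1H-tetrazole-5-thiol | Sc1nnnn1-c1ccccc1 | starting material
33 | 1-bromopropane | CCCBr | starting material
34 | 1-phenyl-5-(propylsulfanyl)-1H-tetrazole | CCCSc1nnnn1-c1ccccc1 | intermediate
35 | 1-phenyl-5-(propylsulfonyl)-1H-tetrazole | CCCS(=O)(=O)c1nnnn1-c1ccccc1 | intermediate
36 | phosphorus ylide from 31 | c1ccccc1P(c1ccccc1)(c1ccccc1)=CC[C@@H](CC)CO[Si](c1ccccc1)(c1ccccc1)C(C)(C)C | intermediate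
37 | tert-butyl{[(2R,4Z)-5-[(3R,5S)-3,5-diethyl-6-methoxy-1,2-dioxan-3-yl]-2-ethylpent-4-en-1-yl]oxy}diphenylsilane (both acetal epimers) | CC(C)(C)[Si](c1ccccc1)(c1ccccc1)OC[C@H](CC)C/C=C\[C@@]1(CC)C[C@H](CC)C(OC)OO1 | intermediate
38 | tert-butyl{[(2R)-5-[(3S,5S)-3,5-diethyl-6-methoxy-1,2-dioxan-3-yl]-2-ethylpentyl]oxy}diphenylsilane (both acetal epimers) | CC(C)(C)[Si](c1ccccc1)(c1ccccc1)OC[C@H](CC)CCC[C@@]1(CC)C[C@H](CC)C(OC)OO1 | intermediate
39 | 1-(tert-butyldimethylsilyloxy)-1-methoxyethene | C=C(OC)O[Si](C)(C)C(C)(C)C | starting material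
40 | peroxycarbenium ion from 38 (C3=O2 cation of the 1,2-dioxane) | CC(C)(C)[Si](c1ccccc1)(c1ccccc1)OC[C@H](CC)CCC[C@@]1(CC)C[C@H](CC)C=[O+]O1 | intermediate
41 | methyl 2-[(3S,4S,6S)-6-[(4R)-5-{[tert-butyl(diphenyl)silyl]oxy}-4-ethylpentyl]-4,6-diethyl-1,2-dioxan-3-yl]acetate | CC(C)(C)[Si](c1ccccc1)(c1ccccc1)OC[C@H](CC)CCC[C@@]1(CC)C[C@H](CC)[C@H](CC(=O)OC)OO1 | intermediate
42 | methyl 2-[(3S,4S,6S)-4,6-diethyl-6-[(4R)-4-ethyl-5-hydroxypentyl]-1,2-dioxan-3-yl]acetate | OC[C@H](CC)CCC[C@@]1(CC)C[C@H](CC)[C@H](CC(=O)OC)OO1 | intermediate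
43 | methyl 2-[(3S,4S,6S)-4,6-diethyl-6-[(4R)-4-ethyl-5-oxopentyl]-1,2-dioxan-3-yl]acetate | O=C[C@H](CC)CCC[C@@]1(CC)C[C@H](CC)[C@H](CC(=O)OC)OO1 | intermediate
44 | potassium salt of α-metalated 35 | CC[CH-]S(=O)(=O)c1nnnn1-c1ccccc1.[K+] | intermediate
45 | methyl 2-[(3S,4S,6S)-4,6-diethyl-6-[(4R,5E)-4-ethyloct-5-en-1-yl]-1,2-dioxan-3-yl]acetate | CC/C=C/[C@H](CC)CCC[C@@]1(CC)C[C@H](CC)[C@H](CC(=O)OC)OO1 | target

**Step count**

Total step count: 28.
Longest linear sequence: 18 steps (steps 2–13, then 23–28).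

**Steps most likely to fail**

1. Step 12. What may go wrong: acid-induced ionisation of the hydroperoxy acetal (loss of methanol or hydrogen peroxide, Hock-type cleavage) may run ahead of epoxide opening, and the C3 acetal centre may later be captured by the new C7 hydroxyl. Fallback (sets out from 12, returns at 19): the peroxide oxygens are brought in as hydrogen peroxide instead of ozone. Aldehyde 12 is treated with HC(OMe)3 and camphorsulfonic acid in methanol, which forms the dimethyl acetal and removes the silyl ether in one operation, giving (2E,5S)-3,5-diethyl-6,6-dimethoxyhex-2-en-1-ol F1. The epoxidation of step 10 then gives [(2S,3S)-3-ethyl-3-[(2S)-2-ethyl-3,3-dimethoxypropyl]oxiran-2-yl]methanol F2. Anhydrous ethereal H2O2 with catalytic phosphomolybdic acid H3PMo12O40 opens the epoxide at the tertiary C6 with inversion to (2S,3R,5S)-3,5-diethyl-3-hydroperoxy-6,6-dimethoxyhexane-1,2-diol F3. A trace of camphorsulfonic acid then closes the ring by peroxyacetalisation of the C6 hydroperoxide onto the C3 acetal, which gives 19.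

2. Step 25. What may go wrong: the Lewis acid may consume the ketene silyl acetal or cleave the O–O bond before C–C bond formation, and equatorial attack may erode the preference at C3. Fallback (sets out from 38, returns at 41): the two-carbon unit is brought in as an allyl group and degraded. Allyltrimethylsilane and SnCl4 in CH2Cl2 at −78 °C, the best-behaved π-nucleophile for alkoxy-dioxanes, should give tert-butyl{[(2R)-5-[(3S,5S,6S)-3,5-diethyl-6-(prop-2-en-1-yl)-1,2-dioxan-3-yl]-2-ethylpentyl]oxy}diphenylsilane F4 by the same axial attack. Ozonolysis in CH2Cl2 at −78 °C with Me2S work-up gives 2-[(3S,4S,6S)-6-[(4R)-5-{[tert-butyl(diphenyl)silyl]oxy}-4-ethylpentyl]-4,6-diethyl-1,2-dioxan-3-yl]acetaldehyde F5. Pinnick oxidation (NaClO2, NaH2PO4, 2-methylbut-2-ene, tBuOH/H2O) gives 2-[(3S,4S,6S)-6-[(4R)-5-{[tert-butyl(diphenyl)silyl]oxy}-4-ethylpentyl]-4,6-diethyl-1,2-dioxan-3-yl]acetic acid F6, and Me3SiCHN2 in MeOH/toluene gives 41.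

3. Step 28. What may go wrong: the sulfonyl carbanion may enolise the β-peroxy ester, followed by β-elimination of the peroxide (ring opening); the α-branched aldehyde may epimerise; the E selectivity may erode. Fallback (sets out from 38, returns at 45): the order is changed so that the base-sensitive ester is made last. HF·pyridine converts 38 into (2R)-5-[(3S,5S)-3,5-diethyl-6-methoxy-1,2-dioxan-3-yl]-2-ethylpentan-1-ol F7. Dess–Martin oxidation gives (2R)-5-[(3S,5S)-3,5-diethyl-6-methoxy-1,2-dioxan-3-yl]-2-ethylpentanal F8. Julia–Kocienski olefination with 35 and KN(SiMe3)2 in DME gives (3S,5S)-3,5-diethyl-3-[(4R,5E)-4-ethyloct-5-en-1-yl]-6-methoxy-1,2-dioxane F9, which has no enolisable ester. The substitution of step 25 (TiCl4, 39, CH2Cl2, −78 °C) on F9 then gives 45 directly.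

**Further compounds**

F1 | step 12 | (2E,5S)-3,5-diethyl-6,6-dimethoxyhex-2-en-1-ol | OC/C=C(CC)/C[C@H](CC)C(OC)OC
F2 | step 12 | [(2S,3S)-3-ethyl-3-[(2S)-2-ethyl-3,3-dimethoxypropyl]oxiran-2-yl]methanol | OC[C@@H]1O[C@@]1(CC)C[C@H](CC)C(OC)OC
F3 | step 12 | (2S,3R,5S)-3,5-diethyl-3-hydroperoxy-6,6-dimethoxyhexane-1,2-diol | OC[C@H](O)[C@](CC)(OO)C[C@H](CC)C(OC)OC
F4 | step 25 | tert-butyl{[(2R)-5-[(3S,5S,6S)-3,5-diethyl-6-(prop-2-en-1-yl)-1,2-dioxan-3-yl]-2-ethylpentyl]oxy}diphenylsilane | CC(C)(C)[Si](c1ccccc1)(c1ccccc1)OC[C@H](CC)CCC[C@@]1(CC)C[C@H](CC)[C@H](CC=C)OO1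
F5 | step 25 | 2-[(3S,4S,6S)-6-[(4R)-5-{[tert-butyl(diphenyl)silyl]oxy}-4-ethylpentyl]-4,6-diethyl-1,2-dioxan-3-yl]acetaldehyde | CC(C)(C)[Si](c1ccccc1)(c1ccccc1)OC[C@H](CC)CCC[C@@]1(CC)C[C@H](CC)[C@H](CC=O)OO1
F6 | step 25 | 2-[(3S,4S,6S)-6-[(4R)-5-{[tert-butyl(diphenyl)silyl]oxy}-4-ethylpentyl]-4,6-diethyl-1,2-dioxan-3-yl]acetic acid | CC(C)(C)[Si](c1ccccc1)(c1ccccc1)OC[C@H](CC)CCC[C@@]1(CC)C[C@H](CC)[C@H](CC(=O)O)OO1
F7 | step 28 | (2R)-5-[(3S,5S)-3,5-diethyl-6-methoxy-1,2-dioxan-3-yl]-2-ethylpentan-1-ol | OC[C@H](CC)CCC[C@@]1(CC)C[C@H](CC)C(OC)OO1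
F8 | step 28 | (2R)-5-[(3S,5S)-3,5-diethyl-6-methoxy-1,2-dioxan-3-yl]-2-ethylpentanal | O=C[C@H](CC)CCC[C@@]1(CC)C[C@H](CC)C(OC)OO1
F9 | step 28 | (3S,5S)-3,5-diethyl-3-[(4R,5E)-4-ethyloct-5-en-1-yl]-6-methoxy-1,2-dioxane | CC/C=C/[C@H](CC)CCC[C@@]1(CC)C[C@H](CC)C(OC)OO1
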